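## Retrosynthetic overview

1. Hippolide E 22 ⇐ 21 by fluoride removal of two silyl ethers and one C-silyl group; 21 ⇐ 14 + 17 by a one-flask anionic [3+2] annulation that makes the C-3–C-2 and C-4–C-5 bonds of the furanone (ring numbering O-1, C-2(=O), C-3, C-4, C-5).
2. Enabling feature: in the 2(5H)-furanone ring O-1 bridges the carbinol carbon C-5 and the acyl carbon C-2. C-5–O-1–C-2 is therefore read as an O-alkyl N,N-diisopropylcarbamate (C-5 as a chiral α-oxy carbanion, polarity reversed; C-2 as its own carbamoyl carbon). C-3=C-4 with the CH2OH on C-4 is read as a propargyl ether, with a pyridylsilyl group on C-3 as temporary activating and directing group.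
3. 14 ⇐ 13 ⇐ allyl sulfoxide 6 + iodide 9 (alkylation, then a [2,3] shift sets the trisubstituted E alkene and its CH2OH); 6 ⇐ 4 ⇐ farnesyl bromide 1 + methallyl alcohol 2.
4. Order of ring formation: the furanone is the only ring; it and its only stereocentre (5R) are made in the key step.

Key step: step 8

Assumption (a remark on the chemistry): the addition of the lithiated carbamate to the alkyne is taken to go with retention at carbon, as other carbon electrophiles do with non-benzylic lithiated carbamates; if it went with inversion, (+)-sparteine would replace (−)-sparteine in step 8.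

## Route

Step 1
Reactants: 1 (2E,6E)-farnesyl bromide; 2 2-methylprop-2-en-1-ol
Product: 4 (5E,9E)-6,10,14-trimethyl-2-methylidenepentadeca-5,9,13-trien-1-ol, via dilithio dianion 3 (not isolated)
Conditions: 2, n-BuLi (2.2 equiv), TMEDA, Et2O/hexane, 0 °C → rt; then 1, −78 °C → rt; H2O
Reagents that add atoms: none
Why: Alkoxide-directed allylic lithiation of 2 gives the symmetric 2-(oxidomethyl)allyl dianion, whose carbon terminus displaces the primary allylic bromide of 1 (SN2 alkylation of an allyllithium) without touching the 2E,6E alkenes; no stereocentre is formed.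

Step 2
Reactants: 4
Product: 6 [(5E,9E)-6,10,14-trimethyl-2-methylidenepentadeca-5,9,13-trien-1-yl] phenyl sulfoxide (racemic at sulfur), via allyl sulfenate 5 (not isolated)
Conditions: n-BuLi, THF, −78 °C; PhSCl, −78 °C → rt
Reagents that add atoms: benzenesulfenyl chloride, ClSc1ccccc1
Why: O-sulfenylation of the lithium alkoxide is followed by the spontaneous [2,3]-sigmatropic sulfenate-to-sulfoxide shift (Mislow–Evans equilibrium, which lies on the sulfoxide side for a primary allyl system); the sulfur stereocentre is not controlled and is lost in step 5.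

Step 3
Reactants: 7 2-iodoethanol; 8 N,N-diisopropylcarbamoyl chloride
Product: 9 2-iodoethyl N,N-diisopropylcarbamate
Conditions: iPr2NEt, DMAP (cat.), CH2Cl2, reflux
Reagents that add atoms: none
Why: O-carbamoylation of a primary alcohol (nucleophilic acyl substitution) under a hindered amine base, so that no alkoxide forms and the iodohydrin does not close to the epoxide.

Step 4
Reactants: 6; 9
Product: 11 (7E,11E)-8,12,16-trimethyl-4-methylidene-3-(phenylsulfinyl)heptadeca-7,11,15-trien-1-yl N,N-diisopropylcarbamate (mixture of diastereomers), via lithiated sulfoxide 10 (not isolated)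
Conditions: LDA, THF, −78 °C; 9, DMPU, −78 → −40 °C
Reagents that add atoms: none
Why: Deprotonation alpha to sulfur and alpha-selective SN2 alkylation of the sulfinyl-stabilised allyl anion by the primary iodide; the new carbon stereocentre is formed without control and is destroyed in step 5.

Step 5
Reactants: 11
Product: 13 (3E,7E,11E)-4-(hydroxymethyl)-8,12,16-trimethylheptadeca-3,7,11,15-tetraen-1-yl N,N-diisopropylcarbamate, via allylic sulfenate 12 (not isolated)
Conditions: Et2NH, MeOH, 40 °C
Reagents that add atoms: none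
Why: Mislow–Evans [2,3]-sigmatropic rearrangement to the allylic sulfenate and S–O cleavage by the thiophile; the envelope transition state with the CH2CH2OCb chain pseudo-equatorial places that chain trans to the new CH2O carbon, which sets the 3E trisubstituted alkene.

Step 6
Reactants: 13
Product: 14 (3E,7E,11E)-4-{[tert-butyl(dimethyl)silyl]oxymethyl}-8,12,16-trimethylheptadeca-3,7,11,15-tetraen-1-yl N,N-diisopropylcarbamate
Conditions: TBSCl, imidazole, DMF, rt
Reagents that add atoms: tert-butyldimethylsilyl chloride, CC(C)(C)[Si](C)(C)Cl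
Why: Silyl ether formation at the only free hydroxyl, which protects the allylic alcohol against the alkyllithium of step 8.

Step 7
Reactants: 15 tert-butyl(dimethyl)(prop-2-yn-1-yloxy)silane; 16 dimethyl(pyridin-2-yl)silane
Product: 17 2-{[3-{[tert-butyl(dimethyl)silyl]oxy}prop-1-yn-1-yl](dimethyl)silyl}pyridine
Conditions: NaOH (10 mol %), DME, 45 °C
Reagents that add atoms: none
Why: Hydroxide-catalysed cross-dehydrogenative coupling of a terminal alkyne C–H with a hydrosilane (silicate activation of Si–H, loss of dihydrogen).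

Step 8
Reactants: 14; 17
Product: 21 (5R)-4-{[tert-butyl(dimethyl)silyl]oxymethyl}-5-[(2E,6E,10E)-3-{[tert-butyl(dimethyl)silyl]oxymethyl}-7,11,15-trimethylhexadeca-2,6,10,14-tetraen-1-yl]-3-[dimethyl(pyridin-2-yl)silyl]furan-2(5H)-one, via lithiated carbamate 18 (not isolated), via alkenyllithium 19 (not isolated), via lithium alkoxide amide 20 (not isolated)
Conditions: sBuLi, (−)-sparteine, Et2O, −78 °C; 17, −78 → −40 °C, then 0 °C; AcOH, PhMe, 60 °C
Reagents that add atoms: none
Why: Proposed new method: sBuLi/(−)-sparteine removes the pro-S hydrogen at C-5 of 14 to give the configurationally stable (S)-α-lithio carbamate 18, the pyridine nitrogen of 17 binds this lithium and the C–Li bond adds syn across the alkyne (complex-induced proximity), carbon to the alkyne carbon that carries CH2OTBS and lithium to the silicon-bearing carbon, to give 19; because the addition is syn, lithium sits cis to the carbamate-bearing carbon and attacks the carbamate carbonyl in an anionic 1,4-O→C carbamoyl shift that gives 20, and acetic acid then closes the cis-hydroxy amide to the lactone with loss of diisopropylamine. The closest known reaction types are the sparteine-mediated intramolecular 5-exo-dig carbolithiation of alkynyl O-carbamates, the pyridylsilyl-directed carbolithiation and copper-catalysed carbomagnesiation of vinyl- and alkynylsilanes, and the anionic Fries-type carbamoyl migration; what is new is their intermolecular union in one flask. The furanone ring is closed in a formal [3+2] mode: C-3 attacks C-2 through a five-membered transition state (5-exo-trig) and O-1 then re-closes on C-2 (5-exo-trig lactonization). The C-5 stereocentre is under reagent control by (−)-sparteine, and retention in the C–Li to C–C step turns (S)-18 into (5R)-21. The step needs regioselectivity (C-5 to C-4, not to C-3) and syn addition; the silyl group is meant to secure both, by stabilising the α-carbanion, by chelating lithium at C-3 through its pyridyl group, and by replacing the acidic terminal C–H of a 1-alkyne. The carbamate that first directs the lithiation ends as the lactone carbonyl C-2, so no protecting group is spent on O-1.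

Step 9
Reactants: 21
Product: 22 hippolide E, (5R)-4-(hydroxymethyl)-5-[(2E,6E,10E)-3-(hydroxymethyl)-7,11,15-trimethylhexadeca-2,6,10,14-tetraen-1-yl]furan-2(5H)-one
Conditions: TBAF, AcOH, THF, 0 → 40 °C
Reagents that add atoms: none
Why: Fluoride cleaves both silyl ethers, and the freed C-4 hydroxymethyl group, cis to silicon, should assist fluoride protodesilylation of the alkenyl–silicon bond; acetic acid buffering is meant to keep the acidic H-5 from exchanging, so that the (5R) centre is kept.

## Compound list

1 | (2E,6E)-farnesyl bromide | CC(C)=CCC/C(C)=C/CC/C(C)=C/CBr | starting material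
2 | 2-methylprop-2-en-1-ol | CC(=C)CO | starting material
3 | dilithiated 2-methylprop-2-en-1-ol (C,O-dianion) | [Li]CC(=C)CO[Li] | intermediate
4 | (5E,9E)-6,10,14-trimethyl-2-methylidenepentadeca-5,9,13-trien-1-ol | CC(C)=CCC/C(C)=C/CC/C(C)=C/CCC(=C)CO | intermediate
5 | (5E,9E)-6,10,14-trimethyl-2-methylidenepentadeca-5,9,13-trien-1-yl benzenesulfenate | CC(C)=CCC/C(C)=C/CC/C(C)=C/CCC(=C)COSc1ccccc1 | intermediate
6 | [(5E,9E)-6,10,14-trimethyl-2-methylidenepentadeca-5,9,13-trien-1-yl] phenyl sulfoxide (racemic at sulfur) | CC(C)=CCC/C(C)=C/CC/C(C)=C/CCC(=C)CS(=O)c1ccccc1 | intermediate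
7 | 2-iodoethanol | OCCI | starting material
8 | N,N-diisopropylcarbamoyl chloride | CC(C)N(C(C)C)C(Cl)=O | starting material
9 | 2-iodoethyl N,N-diisopropylcarbamate | CC(C)N(C(C)C)C(=O)OCCI | intermediate
10 | α-lithio derivative of sulfoxide 6 | CC(C)=CCC/C(C)=C/CC/C(C)=C/CCC(=C)C([Li])S(=O)c1ccccc1 | intermediate
11 | (7E,11E)-8,12,16-trimethyl-4-methylidene-3-(phenylsulfinyl)heptadeca-7,11,15-trien-1-yl N,N-diisopropylcarbamate (mixture of diastereomers) | CC(C)=CCC/C(C)=C/CC/C(C)=C/CCC(=C)C(CCOC(=O)N(C(C)C)C(C)C)S(=O)c1ccccc1 | intermediate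
12 | (3E,7E,11E)-8,12,16-trimethyl-4-[(phenylsulfanyloxy)methyl]heptadeca-3,7,11,15-tetraen-1-yl N,N-diisopropylcarbamate | CC(C)=CCC/C(C)=C/CC/C(C)=C/CC/C(=C\CCOC(=O)N(C(C)C)C(C)C)COSc1ccccc1 | intermediate
13 | (3E,7E,11E)-4-(hydroxymethyl)-8,12,16-trimethylheptadeca-3,7,11,15-tetraen-1-yl N,N-diisopropylcarbamate | CC(C)=CCC/C(C)=C/CC/C(C)=C/CC/C(=C\CCOC(=O)N(C(C)C)C(C)C)CO | intermediate
14 | (3E,7E,11E)-4-{[tert-butyl(dimethyl)silyl]oxymethyl}-8,12,16-trimethylheptadeca-3,7,11,15-tetraen-1-yl N,N-diisopropylcarbamate | CC(C)=CCC/C(C)=C/CC/C(C)=C/CC/C(=C\CCOC(=O)N(C(C)C)C(C)C)CO[Si](C)(C)C(C)(C)C | intermediate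
15 | tert-butyl(dimethyl)(prop-2-yn-1-yloxy)silane | C#CCO[Si](C)(C)C(C)(C)C | starting material
16 | dimethyl(pyridin-2-yl)silane | C[SiH](C)c1ccccn1 | starting material
17 | 2-{[3-{[tert-butyl(dimethyl)silyl]oxy}prop-1-yn-1-yl](dimethyl)silyl}pyridine | CC(C)(C)[Si](C)(C)OCC#C[Si](C)(C)c1ccccn1 | intermediate
18 | (1S)-1-lithio derivative of carbamate 14 (sparteine complex) | CC(C)=CCC/C(C)=C/CC/C(C)=C/CC/C(=C\C[C@@H](OC(=O)N(C(C)C)C(C)C)[Li])CO[Si](C)(C)C(C)(C)C | intermediate
19 | alkenyllithium adduct of 18 and 17 ((R) at the carbamate carbon; lithium on the silyl-bearing carbon, cis to the carbamate-bearing carbon) | CC(C)=CCC/C(C)=C/CC/C(C)=C/CC/C(=C\C[C@@H](OC(=O)N(C(C)C)C(C)C)/C(CO[Si](C)(C)C(C)(C)C)=C(\[Li])[Si](C)(C)c1ccccn1)CO[Si](C)(C)C(C)(C)C | intermediate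
20 | lithium alkoxide of the (4R)-4-hydroxy-2-silyl-alk-2-enoic N,N-diisopropylamide (amide carbonyl cis to the carbinol carbon) | [Li+].CC(C)=CCC/C(C)=C/CC/C(C)=C/CC/C(=C\C[C@@H]([O-])/C(CO[Si](C)(C)C(C)(C)C)=C(\C(=O)N(C(C)C)C(C)C)[Si](C)(C)c1ccccn1)CO[Si](C)(C)C(C)(C)C | intermediate
21 | (5R)-4-{[tert-butyl(dimethyl)silyl]oxymethyl}-5-[(2E,6E,10E)-3-{[tert-butyl(dimethyl)silyl]oxymethyl}-7,11,15-trimethylhexadeca-2,6,10,14-tetraen-1-yl]-3-[dimethyl(pyridin-2-yl)silyl]furan-2(5H)-one | CC(C)=CCC/C(C)=C/CC/C(C)=C/CC/C(=C\C[C@H]1OC(=O)C([Si](C)(C)c2ccccn2)=C1CO[Si](C)(C)C(C)(C)C)CO[Si](C)(C)C(C)(C)C | intermediate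
22 | hippolide E, (5R)-4-(hydroxymethyl)-5-[(2E,6E,10E)-3-(hydroxymethyl)-7,11,15-trimethylhexadeca-2,6,10,14-tetraen-1-yl]furan-2(5H)-one | CC(C)=CCC/C(C)=C/CC/C(C)=C/CC/C(=C\C[C@H]1OC(=O)C=C1CO)CO | target

## Step count and risks

Total step count: 9. Longest linear sequence: 7 steps (1, 2, 4, 5, 6, 8, 9).

Steps most likely to fail:

1. Step 8 (Proposed new method). The lithiated carbamate may decompose before it adds to the alkyne. It may instead remove the propargylic proton of 17 or attack silicon with loss of the acetylide. The hindered diisopropylamide may also be slow to close to the lactone. The fallback uses known chemistry, sets out from 14 and 15 and comes back to the route at 22. Compound 15 is turned into the alkenylboronic ester F1 by copper-catalysed Markovnikov protoboration ((SIMes)CuCl, NaOtBu, B2pin2, MeOH). Compound 14 is lithiated as in step 8 (sBuLi, (−)-sparteine, Et2O, −78 °C) and trapped with F1; the boronate complex undergoes stereospecific 1,2-migration on warming, and NaOH/H2O2 gives the allylic alcohol F2. Retention in the borylation, inversion in the migration and retention in the oxidation lead to the same (R) configuration at C-5. Acryloyl chloride and iPr2NEt give the acrylate F3. Ring-closing metathesis with the second-generation Grubbs catalyst (PhMe, 80 °C) closes C-3=C-4 to the bis-silyl butenolide F4. The conditions of step 9 then give 22.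

2. Step 9. Cleavage of the alkenyl carbon–silicon bond may be slow under buffered fluoride. If the buffer is left out to speed it, proton exchange at C-5 through the 2-oxyfuran anion may erode the enantiopurity. The fallback changes the order of events, sets out from 14 and 17 and comes back at 22. Step 8 is run up to alkoxide 20 and quenched with water instead of hot acid, to give the hydroxy amide F5, which has no acidic hydrogen at the stereocentre. Unbuffered TBAF in THF then removes both silyl ethers and, helped by the freed cis-hydroxymethyl group, the alkenyl silyl group, to give the trihydroxy amide F6. AcOH in PhMe at 60 °C closes the lactone to 22.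

3. Step 2. The sulfenyl chloride may add across the three trisubstituted alkenes (episulfonium formation) in competition with O-sulfenylation. The fallback uses nucleophilic instead of electrophilic sulfur, sets out from 4 and comes back at 6. Diphenyl disulfide and tributylphosphine in THF turn the allylic alcohol into the allyl phenyl sulfide F7. NaIO4 in MeOH/H2O at 0 °C then oxidises sulfur only, to give 6.

## Further compounds

F1 | step 8 | 2-[3-{[tert-butyl(dimethyl)silyl]oxy}prop-1-en-2-yl]-4,4,5,5-tetramethyl-1,3,2-dioxaborolane | CC(C)(C)[Si](C)(C)OCC(=C)B1OC(C)(C)C(C)(C)O1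
F2 | step 8 | (3R,5E,9E,13E)-2-methylidene-3-hydroxy allylic alcohol: (3R,5E,9E,13E)-1-{[tert-butyl(dimethyl)silyl]oxy}-6-{[tert-butyl(dimethyl)silyl]oxymethyl}-10,14,18-trimethyl-2-methylidenenonadeca-5,9,13,17-tetraen-3-ol | CC(C)=CCC/C(C)=C/CC/C(C)=C/CC/C(=C\C[C@@H](O)C(=C)CO[Si](C)(C)C(C)(C)C)CO[Si](C)(C)C(C)(C)C
F3 | step 8 | acrylate ester of F2 | CC(C)=CCC/C(C)=C/CC/C(C)=C/CC/C(=C\C[C@@H](OC(=O)C=C)C(=C)CO[Si](C)(C)C(C)(C)C)CO[Si](C)(C)C(C)(C)C
F4 | step 8 | (5R)-4-{[tert-butyl(dimethyl)silyl]oxymethyl}-5-[(2E,6E,10E)-3-{[tert-butyl(dimethyl)silyl]oxymethyl}-7,11,15-trimethylhexadeca-2,6,10,14-tetraen-1-yl]furan-2(5H)-one | CC(C)=CCC/C(C)=C/CC/C(C)=C/CC/C(=C\C[C@H]1OC(=O)C=C1CO[Si](C)(C)C(C)(C)C)CO[Si](C)(C)C(C)(C)C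
F5 | step 9 | (4R)-4-hydroxy-2-[dimethyl(pyridin-2-yl)silyl] N,N-diisopropyl enamide (protonated form of 20) | CC(C)=CCC/C(C)=C/CC/C(C)=C/CC/C(=C\C[C@@H](O)/C(CO[Si](C)(C)C(C)(C)C)=C(\C(=O)N(C(C)C)C(C)C)[Si](C)(C)c1ccccn1)CO[Si](C)(C)C(C)(C)C
F6 | step 9 | (2Z,4R,6E,10E,14E)-4-hydroxy-3,7-bis(hydroxymethyl)-11,15,19-trimethyl-N,N-diisopropylicosa-2,6,10,14,18-pentaenamide | CC(C)=CCC/C(C)=C/CC/C(C)=C/CC/C(=C\C[C@@H](O)/C(CO)=C\C(=O)N(C(C)C)C(C)C)CO
F7 | step 2 | [(5E,9E)-6,10,14-trimethyl-2-methylidenepentadeca-5,9,13-trien-1-yl] phenyl sulfide | CC(C)=CCC/C(C)=C/CC/C(C)=C/CCC(=C)CSc1ccccc1
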